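The synthesis rests on dismantling the trisubstituted C7=C8 alkene (lactone ring O1, C2–C6; side chain C7–C13 counted from C6) into three pieces. On that alkene C9 and the acetoxymethyl carbon are cis while ring carbon C6 is trans to C9, the signature of a syn addition across a C6–C7≡C8 propynal unit. A cuprate generated from a Z-configured C9–C13 homoallylic iodide (O13 silylated) adds to propiolaldehyde diethyl acetal, and the C7–copper bond is then alkylated with PMBOCH2Cl. C8–C9 and C7–CH2O form in one flask, with three distinguishable oxygen functions. Allylboration, acylation and ring-closing metathesis afterwards supply C6 stereochemistry and the lactone.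

Key step: step 9

Remark (structure check): C6 of the target is (R) (O1 > C7 > C5 > H), C7=C8 is E and C11=C12 is Z.
Remark (assumption): both alkyl ligands of homocuprate 16 are taken to transfer (alkyne : copper = 2 : 1), and step 9 is balanced on that basis.
Remark (design): the lactone is built by allylboration, acylation and metathesis rather than by a vinylogous aldol, because γ-unsubstituted silyl dienolates normally give the (E)-δ-hydroxy enoate, which cannot close to the ring.
Remark (design): 4-methoxybenzyl chloromethyl ether is too labile to buy and store, so it is made fresh in steps 7 and 8.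

Step 1
Reactants: 1 tert-butyl(but-3-yn-1-yloxy)dimethylsilane
Product: 3 methyl 5-[(tert-butyldimethylsilyl)oxy]pent-2-ynoate, via lithium acetylide 2 (not isolated)
Conditions: n-BuLi, THF, −78 °C; ClCO2Me, −78 → 0 °C
Reagents that add atoms: methyl chloroformate, COC(=O)Cl
Why: Deprotonation of the terminal alkyne and C-acylation of the acetylide by the chloroformate (alkyne carboxylation) is routine and leaves the TBS ether untouched.

Step 2
Reactants: 3 methyl 5-[(tert-butyldimethylsilyl)oxy]pent-2-ynoate
Product: 5 methyl (Z)-5-[(tert-butyldimethylsilyl)oxy]-3-methylpent-2-enoate, via alkenylcuprate 4 (not isolated)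
Conditions: Me2CuLi (MeLi, CuI), THF, −78 °C; quench at −78 °C with sat. aq NH4Cl
Reagents that add atoms: lithium dimethylcuprate, [Li+].C[Cu-]C (prepared in the flask from methyllithium, C[Li])
Why: Syn carbocupration of a 2-ynoate by a Gilman reagent puts the new methyl and copper cis, so a cold quench, before 4 can equilibrate through its allenolate, leaves the ester cis to the CH2CH2O chain, which is the Z geometry of C11=C12.

Step 3
Reactants: 5 methyl (Z)-5-[(tert-butyldimethylsilyl)oxy]-3-methylpent-2-enoate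
Product: 6 (Z)-5-[(tert-butyldimethylsilyl)oxy]-3-methylpent-2-en-1-ol
Conditions: DIBAL-H (2.5 equiv), CH2Cl2, −78 → 0 °C; Rochelle salt work-up
Reagents that add atoms: none
Why: DIBAL-H 1,2-reduction of an enoate gives the allylic alcohol without touching the alkene geometry or the silyl ether.

Step 4
Reactants: 6 (Z)-5-[(tert-butyldimethylsilyl)oxy]-3-methylpent-2-en-1-ol
Product: 7 (Z)-1-[(tert-butyldiphenylsilyl)oxy]-5-[(tert-butyldimethylsilyl)oxy]-3-methylpent-2-ene
Conditions: TBDPSCl, imidazole, CH2Cl2, 0 °C → rt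
Reagents that add atoms: tert-butyldiphenylsilyl chloride, CC(C)(C)[Si](Cl)(c1ccccc1)c1ccccc1
Why: Imidazole-promoted silylation of a primary allylic alcohol installs the bulky group that must resist t-BuLi, acid, DDQ and ruthenium until the last step.

Step 5
Reactants: 7 (Z)-1-[(tert-butyldiphenylsilyl)oxy]-5-[(tert-butyldimethylsilyl)oxy]-3-methylpent-2-ene
Product: 8 (Z)-5-[(tert-butyldiphenylsilyl)oxy]-3-methylpent-3-en-1-ol
Conditions: CSA (cat.), MeOH/CH2Cl2, 0 °C
Reagents that add atoms: none
Why: Acid-catalysed methanolysis (selective desilylation) removes the small primary TBS ether much faster than the hindered, far more acid-stable TBDPS ether.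

Step 6
Reactants: 8 (Z)-5-[(tert-butyldiphenylsilyl)oxy]-3-methylpent-3-en-1-ol
Product: 9 (Z)-tert-butyl[(5-iodo-3-methylpent-2-en-1-yl)oxy]diphenylsilane
Conditions: I2, PPh3, imidazole, CH2Cl2, 0 °C
Reagents that add atoms: iodine, II
Why: Appel-type iodination displaces the primary alkoxyphosphonium ion by SN2 under near-neutral conditions that spare the Z-alkene and the silyl ether.

Step 7
Reactants: 10 4-methoxybenzyl alcohol
Product: 12 4-methoxybenzyl methylthiomethyl ether, via sodium alkoxide 11 (not isolated)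
Conditions: NaH, THF, 0 °C; ClCH2SMe, NaI (cat.), 0 °C → rt
Reagents that add atoms: chloromethyl methyl sulfide, CSCCl
Why: Williamson etherification of the alkoxide with the reactive α-chloro sulfide gives the O,S-acetal under base only, so the acid-labile PMB group is never at risk.

Step 8
Reactants: 12 4-methoxybenzyl methylthiomethyl ether
Product: 13 4-methoxybenzyl chloromethyl ether
Conditions: SO2Cl2 (1.0 equiv), CH2Cl2, −78 °C; volatiles removed in vacuo at or below 0 °C; used at once
Reagents that add atoms: sulfuryl chloride, O=S(=O)(Cl)Cl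
Why: Chlorinolysis of an O,S-acetal (S-chlorination, collapse to the oxocarbenium chloride) is the established acid-free entry to chloromethyl ethers of acid-sensitive alcohols, and its by-products are volatile.

Step 9
Reactants: 9 (Z)-tert-butyl[(5-iodo-3-methylpent-2-en-1-yl)oxy]diphenylsilane; 14 propiolaldehyde diethyl acetal; 13 4-methoxybenzyl chloromethyl ether
Product: 18 (2E,6Z)-8-[(tert-butyldiphenylsilyl)oxy]-2-{[(4-methoxybenzyl)oxy]methyl}-6-methylocta-2,6-dienal diethyl acetal, via organolithium 15 (not isolated), via homocuprate 16 (not isolated), via dialkenylcuprate 17 (not isolated)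
Conditions: 9, t-BuLi (2.0 equiv), Et2O/pentane, −78 °C; CuBr·SMe2 (0.5 equiv), −78 → −35 °C; 14 (1.0 equiv), −50 → −35 °C; 13 (1.3 equiv, Et2O/THF), −50 → −25 °C; aq NH4Cl/NH3
Reagents that add atoms: none
Why: Iodine–lithium exchange followed by half an equivalent of copper(I) gives Gilman homocuprate 16, which π-complexes the alkyne of 14 and inserts it in a concerted syn carbocupration, so that C9 goes to the terminal carbon C8 and copper ends on C7. The closest known reaction type is the addition of lithium dialkylcuprates in ether to acetylenic acetals to give linear alkenylcuprates that are captured by reactive alkyl halides, a standard entry to E-2-alkyl-2-enals; only the chain and the electrophile are new here. The linear regiochemistry that the step needs is secured by the acetal of 14, whose oxygens bind the lithium of the cuprate cluster and whose inductive pull places the metal on the neighbouring carbon, while ether rather than THF disfavours simple deprotonation of the alkyne. Alkenylcuprate 17 holds its configuration at −35 °C and below and is alkylated by the very electrophilic chloromethyl ether 13 through oxidative addition and reductive elimination with retention, so C9 and the CH2OPMB carbon finish cis and the masked C6 aldehyde trans to C9 (2E). No ring closes and no stereocentre is created, so the only stereochemical element is this alkene geometry, fixed by syn addition plus retention, with the remote Z-C11=C12 alkene and the bulky TBDPS ether as spectators. Chemoselectivity against loss of ethoxide to the alkoxyallene depends on keeping the mixture below −25 °C until 13 is consumed.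

Step 10
Reactants: 18 (2E,6Z)-8-[(tert-butyldiphenylsilyl)oxy]-2-{[(4-methoxybenzyl)oxy]methyl}-6-methylocta-2,6-dienal diethyl acetal
Product: 19 (2E,6Z)-8-[(tert-butyldiphenylsilyl)oxy]-2-{[(4-methoxybenzyl)oxy]methyl}-6-methylocta-2,6-dienal
Conditions: oxalic acid (cat.), THF/H2O, 0 °C → rt
Reagents that add atoms: water, O
Why: Acetal hydrolysis through an allyl-stabilised oxocarbenium ion runs under acid too mild for PMB or TBDPS ethers, and the E-enal formed (CHO trans to the chain) is the thermodynamically preferred isomer, so geometry is not endangered.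

Step 11
Reactants: 19 (2E,6Z)-8-[(tert-butyldiphenylsilyl)oxy]-2-{[(4-methoxybenzyl)oxy]methyl}-6-methylocta-2,6-dienal
Product: 21 (4R,5E,9Z)-11-[(tert-butyldiphenylsilyl)oxy]-5-{[(4-methoxybenzyl)oxy]methyl}-9-methylundeca-1,5,9-trien-4-ol, via borinate 20 (not isolated)
Conditions: (+)-Ipc2BOMe [the enantiomer made from (−)-α-pinene], allylMgBr (0.95 equiv vs borane), Et2O, 0 °C → rt; 19, −100 → −78 °C; then 3 M NaOH, 30% H2O2, 0 °C → rt
Reagents that add atoms: allylmagnesium bromide, C=CC[Mg]Br (allyl group passed on through the B-allylborane)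
Why: Brown asymmetric allylboration proceeds through a closed Zimmerman–Traxler chair in which the isopinocampheyl ligands from (−)-α-pinene steer the allyl group to the Re face of the aldehyde, which should set C6 as (R), a reagent-controlled outcome well established for α-branched enals.

Step 12
Reactants: 22 diethyl malonate; 23 5-bromo-2-methylpent-2-ene
Product: 25 diethyl 2-(4-methylpent-3-en-1-yl)malonate, via sodium enolate 24 (not isolated)
Conditions: 22 (excess), NaH, THF/DMF, 0 °C; 23, NaI (cat.), 60 °C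
Reagents that add atoms: none
Why: Malonic ester alkylation is a soft-nucleophile SN2 reaction on a primary bromide, and excess malonate suppresses dialkylation.

Step 13
Reactants: 25 diethyl 2-(4-methylpent-3-en-1-yl)malonate
Product: 26 2-(4-methylpent-3-en-1-yl)malonic acid
Conditions: KOH, EtOH/H2O, reflux; then aq HCl, 0 °C
Reagents that add atoms: potassium hydroxide, [K+].[OH-]
Why: Saponification of both esters is unproblematic, and cold acidification avoids premature decarboxylation.

Step 14
Reactants: 26 2-(4-methylpent-3-en-1-yl)malonic acid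
Product: 27 6-methyl-2-methylidenehept-5-enoic acid
Conditions: (CH2O)n, Et2NH, EtOAc, reflux
Reagents that add atoms: paraformaldehyde (reacts as formaldehyde), C=O
Why: Mannich condensation of the monosubstituted malonic acid followed by decarboxylative elimination of the amine is the standard methylenation route to 2-alkylacrylic acids.

Step 15
Reactants: 21 (4R,5E,9Z)-11-[(tert-butyldiphenylsilyl)oxy]-5-{[(4-methoxybenzyl)oxy]methyl}-9-methylundeca-1,5,9-trien-4-ol; 27 6-methyl-2-methylidenehept-5-enoic acid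
Product: 28 the 6-methyl-2-methylidenehept-5-enoate ester of alcohol 21 (C6 still R)
Conditions: DCC, DMAP (cat.), CH2Cl2, 0 °C → rt
Reagents that add atoms: none
Why: Steglich esterification acylates the secondary alcohol at oxygen, so the C6–O bond and its configuration are untouched.

Step 16
Reactants: 28 the 6-methyl-2-methylidenehept-5-enoate ester of alcohol 21
Product: 29 (6R)-6-[(2E,6Z)-8-[(tert-butyldiphenylsilyl)oxy]-1-[(4-methoxybenzyl)oxy]-6-methylocta-2,6-dien-2-yl]-3-(4-methylpent-3-en-1-yl)-5,6-dihydro-2H-pyran-2-one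
Conditions: Grubbs II (5–10 mol %), CH2Cl2 (about 2 mM), reflux
Reagents that add atoms: none
Why: In this ring-closing metathesis the catalyst loads on the only monosubstituted alkene and closes the six-membered ring onto the 1,1-disubstituted acrylate, as is well known for 2-alkylacrylates of homoallylic alcohols, whereas the three trisubstituted alkenes could only give four-, eight- or nine-membered rings.

Step 17
Reactants: 29 PMB- and TBDPS-protected lactone
Product: 30 (6R)-6-[(2E,6Z)-8-[(tert-butyldiphenylsilyl)oxy]-1-hydroxy-6-methylocta-2,6-dien-2-yl]-3-(4-methylpent-3-en-1-yl)-5,6-dihydro-2H-pyran-2-one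
Conditions: DDQ (1.3 equiv), CH2Cl2/pH 7 buffer, 0 °C
Reagents that add atoms: none
Why: Oxidative PMB cleavage (hydride abstraction from the electron-rich benzyl position, then hydrolysis of the oxocarbenium ion) is orthogonal to silyl ether, lactone and unactivated alkenes, and limited DDQ at 0 °C should prevent further oxidation of the allylic alcohol.

Step 18
Reactants: 30 primary allylic alcohol
Product: 31 (2E,6Z)-8-[(tert-butyldiphenylsilyl)oxy]-6-methyl-2-[(2R)-5-(4-methylpent-3-en-1-yl)-6-oxo-3,6-dihydro-2H-pyran-2-yl]octa-2,6-dien-1-yl acetate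
Conditions: Ac2O, pyridine, DMAP (cat.), CH2Cl2, 0 °C → rt
Reagents that add atoms: acetic anhydride, CC(=O)OC(C)=O
Why: DMAP-catalysed acetylation meets a single free hydroxyl group, so the acetate can only land on the C7 oxymethyl carbon.

Step 19
Reactants: 31 TBDPS-protected acetate
Product: 32 CNP0179839.1, (2E,6Z)-8-hydroxy-6-methyl-2-[(2R)-5-(4-methylpent-3-en-1-yl)-6-oxo-3,6-dihydro-2H-pyran-2-yl]octa-2,6-dien-1-yl acetate
Conditions: HF·pyridine, pyridine, THF, 0 °C → rt
Reagents that add atoms: none
Why: Buffered fluoride desilylation frees the C13 alcohol without generating a basic alkoxide, so acetate cleavage, acyl transfer and lactone opening should be avoided.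

Compound list
1 | tert-butyl(but-3-yn-1-yloxy)dimethylsilane (commercial TBS ether of 3-butyn-1-ol) | C#CCCO[Si](C)(C)C(C)(C)C | starting material
2 | lithium acetylide of 1 | [Li]C#CCCO[Si](C)(C)C(C)(C)C | intermediate
3 | methyl 5-[(tert-butyldimethylsilyl)oxy]pent-2-ynoate | COC(=O)C#CCCO[Si](C)(C)C(C)(C)C | intermediate
4 | lithium methyl(alkenyl)cuprate from syn addition to 3 (Cu on C2, cis to the new methyl) | [Li+].CC(C)(C)[Si](C)(C)OCC/C(C)=C(\C(=O)OC)[Cu-]C | intermediate
5 | methyl (Z)-5-[(tert-butyldimethylsilyl)oxy]-3-methylpent-2-enoate | CC(C)(C)[Si](C)(C)OCC/C(C)=C\C(=O)OC | intermediate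
6 | (Z)-5-[(tert-butyldimethylsilyl)oxy]-3-methylpent-2-en-1-ol | CC(C)(C)[Si](C)(C)OCC/C(C)=C\CO | intermediate
7 | (Z)-1-[(tert-butyldiphenylsilyl)oxy]-5-[(tert-butyldimethylsilyl)oxy]-3-methylpent-2-ene | CC(C)(C)[Si](C)(C)OCC/C(C)=C\CO[Si](c1ccccc1)(c1ccccc1)C(C)(C)C | intermediate
8 | (Z)-5-[(tert-butyldiphenylsilyl)oxy]-3-methylpent-3-en-1-ol | OCC/C(C)=C\CO[Si](c1ccccc1)(c1ccccc1)C(C)(C)C | intermediate
9 | (Z)-tert-butyl[(5-iodo-3-methylpent-2-en-1-yl)oxy]diphenylsilane | ICC/C(C)=C\CO[Si](c1ccccc1)(c1ccccc1)C(C)(C)C | intermediate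
10 | 4-methoxybenzyl alcohol | COc1ccc(CO)cc1 | starting material
11 | sodium 4-methoxybenzyl oxide | [Na+].[O-]Cc1ccc(OC)cc1 | intermediate
12 | 4-methoxybenzyl methylthiomethyl ether | COc1ccc(COCSC)cc1 | intermediate
13 | 4-methoxybenzyl chloromethyl ether | COc1ccc(COCCl)cc1 | intermediate
14 | propiolaldehyde diethyl acetal (3,3-diethoxyprop-1-yne) | C#CC(OCC)OCC | starting material
15 | (Z)-{5-[(tert-butyldiphenylsilyl)oxy]-3-methylpent-3-en-1-yl}lithium | [Li]CC/C(C)=C\CO[Si](c1ccccc1)(c1ccccc1)C(C)(C)C | intermediate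
16 | lithium bis{(Z)-5-[(tert-butyldiphenylsilyl)oxy]-3-methylpent-3-en-1-yl}cuprate | [Li+].CC(C)(C)[Si](c1ccccc1)(c1ccccc1)OC/C=C(/C)CC[Cu-]CC/C(C)=C\CO[Si](c1ccccc1)(c1ccccc1)C(C)(C)C | intermediate
17 | lithium dialkenylcuprate from syn addition of 16 to two molecules of 14 (Cu on C7, cis to C9; acetal trans to C9) | [Li+].[Cu-](/C(=C\CC/C(C)=C\CO[Si](c1ccccc1)(c1ccccc1)C(C)(C)C)C(OCC)OCC)/C(=C\CC/C(C)=C\CO[Si](c1ccccc1)(c1ccccc1)C(C)(C)C)C(OCC)OCC | intermediate
18 | (2E,6Z)-8-[(tert-butyldiphenylsilyl)oxy]-2-{[(4-methoxybenzyl)oxy]methyl}-6-methylocta-2,6-dienal diethyl acetal | COc1ccc(COC/C(=C\CC/C(C)=C\CO[Si](c2ccccc2)(c2ccccc2)C(C)(C)C)C(OCC)OCC)cc1 | intermediate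
19 | (2E,6Z)-8-[(tert-butyldiphenylsilyl)oxy]-2-{[(4-methoxybenzyl)oxy]methyl}-6-methylocta-2,6-dienal | COc1ccc(COC/C(=C\CC/C(C)=C\CO[Si](c2ccccc2)(c2ccccc2)C(C)(C)C)C=O)cc1 | intermediate
20 | bis(isopinocampheyl)borinate of alcohol 21 | COc1ccc(COC/C(=C\CC/C(C)=C\CO[Si](c2ccccc2)(c2ccccc2)C(C)(C)C)[C@H](OB([C@H]2C[C@H]3C[C@@H]([C@@H]2C)C3(C)C)[C@H]2C[C@H]3C[C@@H]([C@@H]2C)C3(C)C)CC=C)cc1 | intermediate
21 | (4R,5E,9Z)-11-[(tert-butyldiphenylsilyl)oxy]-5-{[(4-methoxybenzyl)oxy]methyl}-9-methylundeca-1,5,9-trien-4-ol | COc1ccc(COC/C(=C\CC/C(C)=C\CO[Si](c2ccccc2)(c2ccccc2)C(C)(C)C)[C@H](O)CC=C)cc1 | intermediate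
22 | diethyl malonate | CCOC(=O)CC(=O)OCC | starting material
23 | 5-bromo-2-methylpent-2-ene | CC(C)=CCCBr | starting material
24 | sodium enolate of diethyl malonate | [Na+].CCOC(=O)[CH-]C(=O)OCC | intermediate
25 | diethyl 2-(4-methylpent-3-en-1-yl)malonate | CCOC(=O)C(CCC=C(C)C)C(=O)OCC | intermediate
26 | 2-(4-methylpent-3-en-1-yl)malonic acid | OC(=O)C(CCC=C(C)C)C(=O)O | intermediate
27 | 6-methyl-2-methylidenehept-5-enoic acid | C=C(CCC=C(C)C)C(=O)O | intermediate
28 | (4R,5E,9Z)-11-[(tert-butyldiphenylsilyl)oxy]-5-{[(4-methoxybenzyl)oxy]methyl}-9-methylundeca-1,5,9-trien-4-yl 6-methyl-2-methylidenehept-5-enoate | COc1ccc(COC/C(=C\CC/C(C)=C\CO[Si](c2ccccc2)(c2ccccc2)C(C)(C)C)[C@H](OC(=O)C(=C)CCC=C(C)C)CC=C)cc1 | intermediate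
29 | (6R)-lactone with C7-CH2OPMB and C13-OTBDPS | COc1ccc(COC/C(=C\CC/C(C)=C\CO[Si](c2ccccc2)(c2ccccc2)C(C)(C)C)[C@H]2CC=C(CCC=C(C)C)C(=O)O2)cc1 | intermediate
30 | (6R)-lactone with C7-CH2OH and C13-OTBDPS | OC/C(=C\CC/C(C)=C\CO[Si](c1ccccc1)(c1ccccc1)C(C)(C)C)[C@H]1CC=C(CCC=C(C)C)C(=O)O1 | intermediate
31 | (6R)-lactone with C7-CH2OAc and C13-OTBDPS | CC(=O)OC/C(=C\CC/C(C)=C\CO[Si](c1ccccc1)(c1ccccc1)C(C)(C)C)[C@H]1CC=C(CCC=C(C)C)C(=O)O1 | intermediate
32 | CNP0179839.1, (2E,6Z)-8-hydroxy-6-methyl-2-[(2R)-5-(4-methylpent-3-en-1-yl)-6-oxo-3,6-dihydro-2H-pyran-2-yl]octa-2,6-dien-1-yl acetate | CC(=O)OC/C(=C\CC/C(C)=C\CO)[C@H]1CC=C(CCC=C(C)C)C(=O)O1 | target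

Total step count: 19.
Longest linear sequence: 14 steps (steps 1–6, 9–11 and 15–19). Steps 7–8 and 12–14 are side branches.

Steps most likely to fail

1. Step 9.
- What may go wrong: alkylation of the C7–copper bond may be outrun by loss of ethoxide from the alkenylcuprate. It may also be starved by decomposition of the labile chloromethyl ether, and the second cuprate ligand may transfer sluggishly.
- Fallback (C7–carbon bond made by palladium carbonylation instead of cuprate alkylation): it sets out from 9 and 14 and proceeds as far as cuprate 17.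
- Cuprate 17 is quenched at −78 °C with iodine, a capture fast enough to beat elimination. This should give (2Z,6Z)-8-[(tert-butyldiphenylsilyl)oxy]-2-iodo-6-methylocta-2,6-dienal diethyl acetal F1 with retention.
- Methoxycarbonylation (PdCl2(PPh3)2, CO, MeOH, Et3N, DMF) should give the methyl 2-(diethoxymethyl)dienoate F2.
- DIBAL-H at −78 °C should give the 2-(diethoxymethyl)dienol F3.
- NaH/PMBCl etherification comes back to the route at 18. Compound 13 is no longer needed.

2. Step 16.
- What may go wrong: slow closure onto the hindered 1,1-disubstituted acrylate may let intermolecular metathesis at the terminal vinyl or the prenyl terminus, or catalyst decay, take over.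
- Fallback (ring formed by Z-selective olefination and lactonisation instead of metathesis): it sets out from enal 19.
- A catalytic enantioselective Mukaiyama acetate aldol is run with 1-methoxy-1-(trimethylsilyloxy)ethene and a chiral Ti(IV) Lewis acid, the catalyst enantiomer being chosen for Re-face attack. It should give the O-trimethylsilyl aldol adduct F4, which is desilylated in the dilute-acid work-up to the (R)-β-hydroxy ester F5.
- TESCl/imidazole gives the triethylsilyl ether F6, and DIBAL-H at −78 °C gives the β-silyloxy aldehyde F7.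
- Separately, methyl bis(2,2,2-trifluoroethyl)phosphonoacetate is alkylated with bromide 23 (NaH, DMF) to the homoprenyl phosphonate F8.
- Still–Gennari olefination of F7 with F8 (KHMDS, 18-crown-6, THF, −78 °C) should give the Z-enoate F9, in which C5 and the ester are cis.
- CSA in MeOH then removes the TES group and closes the lactone, coming back to the route at 29.

3. Step 11.
- What may go wrong: the α-alkoxymethyl branch may erode facial selectivity, or unconverted Grignard reagent may add without control.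
- Fallback (stereocentre set by ketone reduction instead of C–C bond formation): it sets out from 19.
- AllylMgBr in Et2O at −78 °C gives the racemic homoallylic alcohol F10.
- Buffered Dess–Martin oxidation (NaHCO3, CH2Cl2, 0 °C) gives the allyl alkenyl ketone F11 without conjugation of the β,γ-alkene.
- Corey–Bakshi–Shibata reduction follows, with the (S)-methyl oxazaborolidine and catecholborane at −78 °C. The α-branched alkenyl group acts as the large substituent, which should deliver the (R)-alcohol and come back to the route at 21.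

Further compounds
F1 | step 9 | (2Z,6Z)-8-[(tert-butyldiphenylsilyl)oxy]-2-iodo-6-methylocta-2,6-dienal diethyl acetal | I/C(=C\CC/C(C)=C\CO[Si](c1ccccc1)(c1ccccc1)C(C)(C)C)C(OCC)OCC
F2 | step 9 | methyl (2Z,6Z)-8-[(tert-butyldiphenylsilyl)oxy]-2-(diethoxymethyl)-6-methylocta-2,6-dienoate | COC(=O)/C(=C\CC/C(C)=C\CO[Si](c1ccccc1)(c1ccccc1)C(C)(C)C)C(OCC)OCC
F3 | step 9 | (2E,6Z)-8-[(tert-butyldiphenylsilyl)oxy]-2-(diethoxymethyl)-6-methylocta-2,6-dien-1-ol | OC/C(=C\CC/C(C)=C\CO[Si](c1ccccc1)(c1ccccc1)C(C)(C)C)C(OCC)OCC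
F4 | step 16 | methyl (3R,4E,8Z)-10-[(tert-butyldiphenylsilyl)oxy]-4-{[(4-methoxybenzyl)oxy]methyl}-8-methyl-3-[(trimethylsilyl)oxy]deca-4,8-dienoate | COc1ccc(COC/C(=C\CC/C(C)=C\CO[Si](c2ccccc2)(c2ccccc2)C(C)(C)C)[C@H](O[Si](C)(C)C)CC(=O)OC)cc1
F5 | step 16 | methyl (3R,4E,8Z)-10-[(tert-butyldiphenylsilyl)oxy]-3-hydroxy-4-{[(4-methoxybenzyl)oxy]methyl}-8-methyldeca-4,8-dienoate | COc1ccc(COC/C(=C\CC/C(C)=C\CO[Si](c2ccccc2)(c2ccccc2)C(C)(C)C)[C@H](O)CC(=O)OC)cc1
F6 | step 16 | methyl (3R,4E,8Z)-10-[(tert-butyldiphenylsilyl)oxy]-4-{[(4-methoxybenzyl)oxy]methyl}-8-methyl-3-[(triethylsilyl)oxy]deca-4,8-dienoate | COc1ccc(COC/C(=C\CC/C(C)=C\CO[Si](c2ccccc2)(c2ccccc2)C(C)(C)C)[C@H](O[Si](CC)(CC)CC)CC(=O)OC)cc1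
F7 | step 16 | (3R,4E,8Z)-10-[(tert-butyldiphenylsilyl)oxy]-4-{[(4-methoxybenzyl)oxy]methyl}-8-methyl-3-[(triethylsilyl)oxy]deca-4,8-dienal | COc1ccc(COC/C(=C\CC/C(C)=C\CO[Si](c2ccccc2)(c2ccccc2)C(C)(C)C)[C@H](O[Si](CC)(CC)CC)CC=O)cc1
F8 | step 16 | methyl 2-[bis(2,2,2-trifluoroethoxy)phosphoryl]-6-methylhept-5-enoate | COC(=O)C(CCC=C(C)C)P(=O)(OCC(F)(F)F)OCC(F)(F)F
F9 | step 16 | methyl (2Z,5R,6E,10Z)-12-[(tert-butyldiphenylsilyl)oxy]-6-{[(4-methoxybenzyl)oxy]methyl}-10-methyl-2-(4-methylpent-3-en-1-yl)-5-[(triethylsilyl)oxy]dodeca-2,6,10-trienoate | COc1ccc(COC/C(=C\CC/C(C)=C\CO[Si](c2ccccc2)(c2ccccc2)C(C)(C)C)[C@H](O[Si](CC)(CC)CC)C/C=C(/CCC=C(C)C)C(=O)OC)cc1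
F10 | step 11 | racemic (5E,9Z)-11-[(tert-butyldiphenylsilyl)oxy]-5-{[(4-methoxybenzyl)oxy]methyl}-9-methylundeca-1,5,9-trien-4-ol | COc1ccc(COC/C(=C\CC/C(C)=C\CO[Si](c2ccccc2)(c2ccccc2)C(C)(C)C)C(O)CC=C)cc1
F11 | step 11 | (5E,9Z)-11-[(tert-butyldiphenylsilyl)oxy]-5-{[(4-methoxybenzyl)oxy]methyl}-9-methylundeca-1,5,9-trien-4-one | COc1ccc(COC/C(=C\CC/C(C)=C\CO[Si](c2ccccc2)(c2ccccc2)C(C)(C)C)C(=O)CC=C)cc1
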